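Fold the recipe of south into one number before any result is seen.

| flask | starting material | partner | protic impurity | temperature | remark | time |
|---|---|---|---|---|---|---|
| maple | 0.62 M | 0.37 M | 0.31 M | 55 °C | run made earlier |  |
| cedar | 0.62 M | 0.56 M | 0.31 M | 80 °C | run made earlier |  |
| larch | 0.62 M | 0.744 M | 0.62 M | 55 °C | run made earlier |  |
| south | 0.62 M | 0.744 M | 0.310 M | 80 °C |  | 3.0 min |
| north-east | 0.62 M | 0.744 M | 0.310 M | 60 °C |  | 3.0 min |
| east | 0.62 M | 0.744 M | 0.310 M | 100 °C |  | 3.0 min |

| run | time / min | target / % |
|---|---|---|
| maple | 0.667 | 0 |
| maple | 1.00 | 0 |
| maple | 2.50 | 2 |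
| maple | 5.00 | 1 |
| maple | 8.00 | 2 |
| cedar | 0.200 | 0 |
| cedar | 0.667 | 3 |
| cedar | 1.00 | 5 |
| cedar | 1.50 | 10 |
| cedar | 2.50 | 15 |
| larch | 1.50 | 0 |
| larch | 3.00 | 0 |
| larch | 5.00 | 3 |
| larch | 6.00 | 1 |
| larch | 8.00 | 2 |

(standard deviation of a reading: 1.5 percentage points)

- the best flask by amount of target, in percent of the starting material charged; "all alike" if 1.5 percentage points covers them all (south / north-east / east / all alike)
- amount of target at the end, in percent of the starting material charged, south
- amount of target at the end, in percent of the starting material charged, north-east
- amount of target at the end, in percent of the starting material charged, east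



1. South and the cedar run share c(starting material), c(protic impurity) and temperature. They differ in c(partner) and in time. Assume, with those three held, that target forms at a rate proportional to c(partner), so that target follows the product of c(partner) and time.

2. That product gives 1.59 for south. This dose ratio, c(partner) times time in a flask over the same product in a reference reading at equal temperature, says how many times the reference amount of target to expect.

3. The last cedar reading, 15% at 2.50 min, therefore becomes 23.9% for south.

4. The cedar run itself tests the number. Between 1.00 min and 2.50 min the dose grows 2.50-fold and the reading 3.00-fold, on readings with a scatter of 1.5 percentage points. The ratio holds temperature fixed, so it speaks for south and gives nothing for north-east or east.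

5. The forecast names east as best, with 23% for south (17% to 30%), 3% for north-east (1% to 6%) and 55% for east (33% to 85%). For east it warns that “the protic impurity may consume up to half the starting material”. Its south value differs slightly from the 23.9% reckoned here.

6. The flasks give 21.4% in south, 1.71% in north-east and 48.3% in east, so east is best, and the forecast for east stands 6.7 points too high.

    starting material → intermediate B (k = 0.00950 s⁻¹, Ea = 106 kJ mol⁻¹)
    intermediate C → side product (k = 0.00190 s⁻¹, Ea = 108 kJ mol⁻¹)
    partner + protic impurity → quenched reagent (k = 0.0110 L mol⁻¹ s⁻¹, Ea = 54.0 kJ mol⁻¹)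
    partner + intermediate B → target (k = 0.00910 L mol⁻¹ s⁻¹, Ea = 78.0 kJ mol⁻¹)
    starting material → intermediate A (k = 0.0100 s⁻¹, Ea = 91.0 kJ mol⁻¹)
    intermediate A → intermediate C (k = 0.0660 s⁻¹, Ea = 106 kJ mol⁻¹)
    (constants at 80 °C)

South ended below its estimate: the ratio 1.59 gave 23.9% and the flask holds 21.4%. A neighbouring flask repeats north-east with 3.0 M of partner and the same time, so its dose ratio against north-east is 4.03. That turns 1.71% into 6.89%. The neighbour holds 5.75%, which is 3.36 times the amount in north-east.

The data were generated by integration from invented constants.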